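Ring C (the methoxy ring) is built from acyclic pieces instead of by methylating a phenol. Its C–OCH3 carbon, flanked by the C-methyl carbon and the butanoyl-bearing carbon, arrives preformed in 1-methoxyhex-1-yn-3-one. One Diels–Alder/aromatisation with a 1-methoxy-1,3-bis(trimethylsilyloxy)penta-1,3-diene forms the C(CH3)–C(OCH3) and C(butanoyl)–C(OH) bonds and closes the benzene ring with all six substituents in place. The diene already carries tribenzylated ring B on its central carbon through the future CH2 bridge, and its ring B ketone is masked as a silyl enol ether. Hydrogenolysis and a directed CH2 bridge to ring A (the gem-dimethyl triketone ring) finish the target.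

Key step: step 9

Remarks on the chemistry:
- The target has no stereocentre and is taken as the tautomer drawn in its SMILES. The double-bond geometries given for 5, 7 and 8 are the expected major isomers; they disappear in the following step or on aromatisation, so isomer mixtures are acceptable.
- The butanoyl ketone on ring B has α-hydrogens and cannot be expected to stay untouched when the diene is generated with a lithium amide. It is therefore silylated on purpose (precursor 8, same carbon skeleton) and returned to the ketone in the work-up of the key step.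
- The benzylic carbon is joined to the β-keto ester by condensation and conjugate reduction, which avoids a 2,4,6-trialkoxybenzyl halide that would alkylate its own ring.

Step 1
Reactants: 1 1-(2,4,6-trihydroxyphenyl)butan-1-one
Product: 2 1-[2,4,6-tris(benzyloxy)phenyl]butan-1-one
Conditions: BnBr (3.6 equiv), K2CO3 (4 equiv), DMF, 80 °C
Reagents that add atoms: benzyl bromide, BrCc1ccccc1
Why: Williamson ether synthesis; with a carbonate base in a dipolar aprotic solvent the acylphloroglucinol should be alkylated on oxygen and not on carbon, and heating carries the reaction past the two chelated ortho hydroxyls.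

Step 2
Reactants: 2 1-[2,4,6-tris(benzyloxy)phenyl]butan-1-one
Product: 3 2,4,6-tris(benzyloxy)-3-butanoylbenzaldehyde
Conditions: POCl3 (1.5 equiv), DMF, 0 → 40 °C; then ice/H2O
Reagents that add atoms: N,N-dimethylformamide, CN(C)C=O; water, O
Why: Vilsmeier–Haack formylation; each of the two equivalent ring CH positions is ortho to two benzyloxy groups and para to the third, so the chloroiminium ion should substitute there under mild conditions, and the first formyl group deactivates the ring against a second one.

Step 3
Reactants: 3 2,4,6-tris(benzyloxy)-3-butanoylbenzaldehyde; 4 methyl 3-oxopentanoate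
Product: 5 methyl (2Z)-2-{[2,4,6-tris(benzyloxy)-3-butanoylphenyl]methylidene}-3-oxopentanoate
Conditions: 4 (1.5 equiv), piperidine (0.2 equiv), AcOH (0.2 equiv), toluene, reflux, Dean–Stark trap
Reagents that add atoms: none
Why: Knoevenagel condensation driven by azeotropic removal of water; the aldehyde has no α-hydrogen and is far more electrophilic than the twisted, di-ortho-substituted aryl ketone, so only the formyl group should condense.

Step 4
Reactants: 5 methyl (2Z)-2-{[2,4,6-tris(benzyloxy)-3-butanoylphenyl]methylidene}-3-oxopentanoate
Product: 6 methyl 2-{[2,4,6-tris(benzyloxy)-3-butanoylphenyl]methyl}-3-oxopentanoate (racemic)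
Conditions: diethyl 2,6-dimethyl-1,4-dihydropyridine-3,5-dicarboxylate (Hantzsch ester, 1.3 equiv), SiO2, toluene, 80 °C
Reagents that add atoms: none
Why: Conjugate reduction by transfer hydrogenation; the dihydropyridine delivers hydride only to the doubly activated alkylidene β-keto ester and should leave benzyl ethers, the ester and both ketones untouched.

Step 5
Reactants: 6 methyl 2-{[2,4,6-tris(benzyloxy)-3-butanoylphenyl]methyl}-3-oxopentanoate
Product: 7 methyl (2Z)-2-{[2,4,6-tris(benzyloxy)-3-butanoylphenyl]methyl}-3-(trimethylsilyloxy)pent-2-enoate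
Conditions: TMSCl (1.5 equiv), Et3N (1.6 equiv), toluene, 20 °C; filtration under argon, used crude
Reagents that add atoms: chlorotrimethylsilane, C[Si](C)(C)Cl
Why: Silyl enol ether formation by soft enolisation, selective because only the 1,3-dicarbonyl unit is acidic enough for an amine base while the isolated aryl ketone is not.

Step 6
Reactants: 7 methyl (2Z)-2-{[2,4,6-tris(benzyloxy)-3-butanoylphenyl]methyl}-3-(trimethylsilyloxy)pent-2-enoate
Product: 8 (1Z,3Z)-1-methoxy-1,3-bis(trimethylsilyloxy)penta-1,3-diene carrying on C2 the 2,4,6-tris(benzyloxy)benzyl group of ring B, whose butanoyl group is held as its (Z)-trimethylsilyl enol ether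
Conditions: LiN(iPr)2 (2.4 equiv), THF, −78 °C; then TMSCl (3 equiv), −78 → 20 °C; pentane, filtration under argon, used crude
Reagents that add atoms: chlorotrimethylsilane, C[Si](C)(C)Cl
Why: Kinetic deprotonation removes a γ-hydrogen of the β-silyloxy enoate and an α-hydrogen of the ring B ketone and both enolates are O-silylated, which is the standard second stage in the preparation of 1-alkoxy-1,3-bis(silyloxy)-1,3-dienes; the excess of base is deliberate so that one fully silylated compound results and not a mixture.

Step 7
Reactants: 9 butanoyl chloride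
Product: 10 N-methoxy-N-methylbutanamide
Conditions: MeNH(OMe)·HCl (1.1 equiv), Et3N (2.2 equiv), CH2Cl2, 0 → 20 °C
Reagents that add atoms: N,O-dimethylhydroxylamine hydrochloride, CNOC.Cl
Why: Amide formation by N-acylation of the hydroxylamine with the acid chloride (Schotten–Baumann type), a routine preparation of an N-methoxy-N-methylamide.

Step 8
Reactants: 11 2-chloro-1,1-dimethoxyethane; 10 N-methoxy-N-methylbutanamide
Product: 13 1-methoxyhex-1-yn-3-one, via lithium methoxyacetylide 12 (not isolated)
Conditions: 11 (1.3 equiv), LiNEt2 (3 equiv per 11, from Et2NH and n-BuLi), THF, 0 °C; then 10, −78 → −30 °C; aq NH4Cl at low temperature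
Reagents that add atoms: none
Why: Twofold elimination (CH3OH, then HCl) and deprotonation of the chloroacetal should give the alkoxyacetylide without isolation of volatile methoxyacetylene, and its acylation by the N-methoxy-N-methylamide stops at the ketone because the chelated tetrahedral adduct survives until work-up (Weinreb ketone synthesis).

Step 9
Reactants: 8 tris-silylated ring B-substituted diene; 13 1-methoxyhex-1-yn-3-one
Product: 15 1-[3-({2,4,6-tris(benzyloxy)-3-butanoylphenyl}methyl)-2,4-dihydroxy-6-methoxy-5-methylphenyl]butan-1-one (tribenzylated ring B joined by CH2 to free ring C), via cyclohexa-1,4-diene cycloadduct 14 (not isolated)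
Conditions: 13 (1.5 equiv), toluene, 20 → 80 °C, argon; then HCl (cat.) in MeOH, 0 → 20 °C
Reagents that add atoms: none
Why: Proposed new method: ketene acetal diene 8 and push–pull ynone 13 are expected to combine in a normal-demand [4+2] cycloaddition, concerted but asynchronous or stepwise by Mukaiyama–Michael attack of the CH(CH3) terminus on the methoxy-bearing β-carbon followed by attack of the allenolate α-carbon on the silyloxycarbenium carbon, to give cyclohexa-1,4-diene 14, which methanolic acid desilylates and aromatises by 1,4-loss of CH3OH from the acetal carbon. The closest known reaction type is the Diels–Alder/aromatisation of 1-alkoxy-1,3-bis(silyloxy)-1,3-dienes with acetylenic esters and ketones; a β-alkoxy ynone has not been shown as the partner, hence the label. Ring C closes as a six-membered carbocycle by intermolecular [4+2] annulation, which in the stepwise picture is a 6-exo-trig closure onto the activated ester carbon. No stereocentre has to be controlled, because the two sp3 ring carbons of 14 become aromatic. The step needs head-to-tail regioselectivity and [4+2] instead of [3+3] closure: the first is secured by the matched polarisation (largest HOMO coefficient of 8 at C4, electrophilic β-carbon of 13), which places OCH3 between CH3 and the butanoyl group, the second by the benzylic substituent on the central diene carbon and by the absence of a Lewis acid. The silyl enol ether on ring B is a much weaker nucleophile than the ketene acetal and is returned to the ketone in the work-up, for which methanol is used so that any exchange at the vinylogous ester carbon can only give back OCH3.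

Step 10
Reactants: 15 tribenzylated ring B joined by CH2 to free ring C
Product: 16 1-{3-[(3-butanoyl-2,4,6-trihydroxyphenyl)methyl]-2,4-dihydroxy-6-methoxy-5-methylphenyl}butan-1-one
Conditions: H2 (1 atm), 10% Pd/C, EtOAc/MeOH, 20 °C
Reagents that add atoms: none
Why: Hydrogenolysis of the three benzyl ethers under neutral conditions, to which the diarylmethane bridge, the aryl methyl ether and the chelated aryl ketones should be inert at ambient pressure and temperature.

Step 11
Reactants: 1 1-(2,4,6-trihydroxyphenyl)butan-1-one
Product: 17 2-butanoyl-3,5-dihydroxy-6,6-dimethylcyclohexa-2,4-dien-1-one (ring A, butyrylfilicinic acid)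
Conditions: MeI (2.2 equiv), NaOMe, MeOH, 0 → 20 °C; then dilute HCl; chromatography
Reagents that add atoms: iodomethane, CI
Why: Dearomatising double C-methylation of the phloroglucinol anion; the protic medium and the sodium counter-ion direct iodomethane to carbon, and the second methyl group should enter the same carbon to give the gem-dimethyl trione, the established access to acylfilicinic acids, from which mono- and over-methylated material is separated.

Step 12
Reactants: 17 2-butanoyl-3,5-dihydroxy-6,6-dimethylcyclohexa-2,4-dien-1-one; 16 1-{3-[(3-butanoyl-2,4,6-trihydroxyphenyl)methyl]-2,4-dihydroxy-6-methoxy-5-methylphenyl}butan-1-one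
Product: 19 Filixsaure as drawn in the target SMILES (2-butanoyl-4-({3-butanoyl-5-[(3-butanoyl-2,6-dihydroxy-4-methoxy-5-methylphenyl)methyl]-2,4,6-trihydroxyphenyl}methyl)-3,5-dihydroxy-6,6-dimethylcyclohexa-2,4-dien-1-one), via ring A Mannich base 18 (not isolated)
Conditions: 17 (1.3 equiv), Me2N=CH2+ I− (1.25 equiv), Et3N (1.3 equiv), MeCN, 0 → 20 °C; then 16 (1 equiv), 60 °C; dilute HCl work-up
Reagents that add atoms: dimethylmethylideneammonium iodide, C=[N+](C)C.[I-]
Why: Mannich aminomethylation of the vinylogous acid 17 with a preformed iminium salt, then thermal loss of Me2NH to a 2-methylene-1,3-dione that is captured in a Michael/Friedel–Crafts sense by the only free ring carbon of 16 (on ring B, ring C being fully substituted); fixing the CH2 unit on one partner first avoids the statistical mixture of a three-component formaldehyde condensation.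

Compound list
1 | 1-(2,4,6-trihydroxyphenyl)butan-1-one | CCCC(=O)c1c(O)cc(O)cc1O | starting material
2 | 1-[2,4,6-tris(benzyloxy)phenyl]butan-1-one | CCCC(=O)c1c(OCc2ccccc2)cc(OCc2ccccc2)cc1OCc1ccccc1 | intermediate
3 | 2,4,6-tris(benzyloxy)-3-butanoylbenzaldehyde | CCCC(=O)c1c(OCc2ccccc2)cc(OCc2ccccc2)c(C=O)c1OCc1ccccc1 | intermediate
4 | methyl 3-oxopentanoate | CCC(=O)CC(=O)OC | starting material
5 | methyl (2Z)-2-{[2,4,6-tris(benzyloxy)-3-butanoylphenyl]methylidene}-3-oxopentanoate | CCC(=O)/C(C(=O)OC)=C/c1c(OCc2ccccc2)cc(OCc2ccccc2)c(C(=O)CCC)c1OCc1ccccc1 | intermediate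
6 | methyl 2-{[2,4,6-tris(benzyloxy)-3-butanoylphenyl]methyl}-3-oxopentanoate (racemic; the stereocentre is removed in step 5) | CCC(=O)C(Cc1c(OCc2ccccc2)cc(OCc2ccccc2)c(C(=O)CCC)c1OCc1ccccc1)C(=O)OC | intermediate
7 | methyl (2Z)-2-{[2,4,6-tris(benzyloxy)-3-butanoylphenyl]methyl}-3-(trimethylsilyloxy)pent-2-enoate | CC/C(O[Si](C)(C)C)=C(\Cc1c(OCc2ccccc2)cc(OCc2ccccc2)c(C(=O)CCC)c1OCc1ccccc1)C(=O)OC | intermediate
8 | (1Z,3Z)-1-methoxy-1,3-bis(trimethylsilyloxy)penta-1,3-diene with the {2,4,6-tris(benzyloxy)-3-[(1Z)-1-(trimethylsilyloxy)but-1-en-1-yl]phenyl}methyl group on C2 | C/C=C(O[Si](C)(C)C)/C(Cc1c(OCc2ccccc2)cc(OCc2ccccc2)c(/C(O[Si](C)(C)C)=C/CC)c1OCc1ccccc1)=C(/OC)O[Si](C)(C)C | intermediate (precursor of the key step)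
9 | butanoyl chloride | CCCC(=O)Cl | starting material
10 | N-methoxy-N-methylbutanamide | CCCC(=O)N(C)OC | intermediate
11 | 2-chloro-1,1-dimethoxyethane | COC(CCl)OC | starting material
12 | lithium methoxyacetylide | [Li]C#COC | intermediate (not isolated)
13 | 1-methoxyhex-1-yn-3-one | CCCC(=O)C#COC | intermediate
14 | 1-[5-({2,4,6-tris(benzyloxy)-3-[(1Z)-1-(trimethylsilyloxy)but-1-en-1-yl]phenyl}methyl)-2,6-dimethoxy-3-methyl-4,6-bis(trimethylsilyloxy)cyclohexa-1,4-dien-1-yl]butan-1-one (diastereomer mixture; both sp3 centres are lost on aromatisation) | CCCC(=O)C1=C(OC)C(C)C(O[Si](C)(C)C)=C(Cc2c(OCc3ccccc3)cc(OCc3ccccc3)c(/C(O[Si](C)(C)C)=C/CC)c2OCc2ccccc2)C1(OC)O[Si](C)(C)C | intermediate (not isolated)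
15 | 1-[3-({2,4,6-tris(benzyloxy)-3-butanoylphenyl}methyl)-2,4-dihydroxy-6-methoxy-5-methylphenyl]butan-1-one | CCCC(=O)c1c(OCc2ccccc2)cc(OCc2ccccc2)c(Cc2c(O)c(C)c(OC)c(C(=O)CCC)c2O)c1OCc1ccccc1 | intermediate (product of the key step)
16 | 1-{3-[(3-butanoyl-2,4,6-trihydroxyphenyl)methyl]-2,4-dihydroxy-6-methoxy-5-methylphenyl}butan-1-one | CCCC(=O)c1c(O)cc(O)c(Cc2c(O)c(C)c(OC)c(C(=O)CCC)c2O)c1O | intermediate
17 | 2-butanoyl-3,5-dihydroxy-6,6-dimethylcyclohexa-2,4-dien-1-one | CCCC(=O)C1=C(O)C=C(O)C(C)(C)C1=O | intermediate
18 | 2-butanoyl-4-[(dimethylamino)methyl]-3,5-dihydroxy-6,6-dimethylcyclohexa-2,4-dien-1-one | CCCC(=O)C1=C(O)C(CN(C)C)=C(O)C(C)(C)C1=O | intermediate (not isolated)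
19 | Filixsaure (target as drawn) | CCCC(=O)C1=C(O)C(Cc2c(O)c(Cc3c(O)c(C)c(OC)c(C(=O)CCC)c3O)c(O)c(C(=O)CCC)c2O)=C(O)C(C)(C)C1=O | target

Total step count: 12. Longest linear sequence: 9 steps (steps 1, 2, 3, 4, 5, 6, 9, 10, 12).

Steps most likely to fail

Step 9 (key step). The donor-substituted ynone may be too weak a dienophile, so that the diene desilylates or decomposes before it reacts. Conjugate addition may also be followed by expulsion of methoxide from the β-carbon, by closure through the ketone carbonyl, or by loss of silanol instead of methanol, each of which would spoil the substitution pattern of ring C. The fallback makes ring C by classical arene chemistry and joins it to ring B by Friedel–Crafts benzylation; it sets out from 1 and 3 and comes back to the route at 15. Mono-C-methylation of 1 (MeI, 1 equiv, NaOMe, MeOH) would give 1-(2,4,6-trihydroxy-3-methylphenyl)butan-1-one F1. Benzylation with two equivalents of BnBr (K2CO3, acetone) should take the para hydroxyl and the less hindered ortho hydroxyl to give 1-[4,6-bis(benzyloxy)-2-hydroxy-3-methylphenyl]butan-1-one F2; the discrimination between the two chelated hydroxyls is expected to be modest, so the isomer would have to be removed by chromatography. Methylation of the remaining chelated hydroxyl (Me2SO4, K2CO3, acetone, reflux) would give 1-[4,6-bis(benzyloxy)-2-methoxy-3-methylphenyl]butan-1-one F3, and hydrogenolysis (H2, Pd/C, EtOAc) the ring C monomer 1-(4,6-dihydroxy-2-methoxy-3-methylphenyl)butan-1-one F4. Aldehyde 3 would be reduced (NaBH4, THF/MeOH, 0 °C, the hindered ketone being left alone) to 1-[2,4,6-tris(benzyloxy)-3-(hydroxymethyl)phenyl]butan-1-one F5. Under catalytic acid (TsOH, CH2Cl2, 0 °C) F5 ionises to a stabilised benzylic cation that alkylates an excess of the more nucleophilic free phenol F4 at its only unsubstituted ring carbon, giving 15.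

Step 12. The CH2 unit may be transferred instead of fixed: retro-Mannich release of the iminium ion or reversible opening of the existing diarylmethane bridge under the mildly basic, warm conditions would scramble the partners into symmetrical dimers. The fallback reverses the roles of the two partners; it sets out from 16 and comes back at 19. Compound 16 would be aminomethylated at the free ring B carbon (Me2N=CH2+ I−, Et3N, MeCN, 0 °C) to 1-{3-[(3-butanoyl-5-[(dimethylamino)methyl]-2,4,6-trihydroxyphenyl)methyl]-2,4-dihydroxy-6-methoxy-5-methylphenyl}butan-1-one F6. Warming F6 with an excess of 17 in dioxane should expel Me2NH, and the ortho-quinone methide of ring B would then be trapped by the strongly nucleophilic enol carbon of 17 to give 19.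

Step 3. The aldehyde is flanked by two benzyloxy groups and is electron-rich, so the condensation may be slow, may stop at an unfavourable equilibrium, or may be overtaken by self-condensation of the keto ester. The fallback replaces condensation and reduction by an enolate alkylation; it sets out from 3 and comes back at 6, bypassing 5. Aldehyde 3 would be reduced (NaBH4, THF/MeOH, 0 °C) to 1-[2,4,6-tris(benzyloxy)-3-(hydroxymethyl)phenyl]butan-1-one F5 and converted under neutral Appel conditions (CBr4, PPh3, CH2Cl2, 0 °C) into 1-[2,4,6-tris(benzyloxy)-3-(bromomethyl)phenyl]butan-1-one F7. F7 would be used at once, without storage, to alkylate the sodium enolate of 4 (NaH, THF, 0 °C, 4 in excess to suppress dialkylation), giving 6.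

Further compounds
F1 | step 9 | 1-(2,4,6-trihydroxy-3-methylphenyl)butan-1-one | CCCC(=O)c1c(O)cc(O)c(C)c1O
F2 | step 9 | 1-[4,6-bis(benzyloxy)-2-hydroxy-3-methylphenyl]butan-1-one | CCCC(=O)c1c(O)c(C)c(OCc2ccccc2)cc1OCc1ccccc1
F3 | step 9 | 1-[4,6-bis(benzyloxy)-2-methoxy-3-methylphenyl]butan-1-one | CCCC(=O)c1c(OC)c(C)c(OCc2ccccc2)cc1OCc1ccccc1
F4 | step 9 | 1-(4,6-dihydroxy-2-methoxy-3-methylphenyl)butan-1-one | CCCC(=O)c1c(OC)c(C)c(O)cc1O
F5 | step 9 | 1-[2,4,6-tris(benzyloxy)-3-(hydroxymethyl)phenyl]butan-1-one | CCCC(=O)c1c(OCc2ccccc2)cc(OCc2ccccc2)c(CO)c1OCc1ccccc1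
F6 | step 12 | 1-{3-[(3-butanoyl-5-[(dimethylamino)methyl]-2,4,6-trihydroxyphenyl)methyl]-2,4-dihydroxy-6-methoxy-5-methylphenyl}butan-1-one | CCCC(=O)c1c(O)c(CN(C)C)c(O)c(Cc2c(O)c(C)c(OC)c(C(=O)CCC)c2O)c1O
F7 | step 3 | 1-[2,4,6-tris(benzyloxy)-3-(bromomethyl)phenyl]butan-1-one | CCCC(=O)c1c(OCc2ccccc2)cc(OCc2ccccc2)c(CBr)c1OCc1ccccc1
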